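**Retrosynthetic overview**

1. The target is read as a cis-fused drimane; the aryl ether (Mitsunobu reaction with isofraxidin) and the acetate are made last.
2. C11 and the exocyclic C8=C12 alkene come from one SE2′ hydroxymethylation of an allylsilane (Si–C12–C8=C9); the one-carbon bridge left on C6 by the key step is removed by hydrodecarboxylation.
3. Rings A and B are formed together by an intramolecular Diels–Alder reaction (C5–C10 and C6–C7) of a monocyclic precursor: a Z-2-(silylmethyl)diene C7=C8–C9=C10, tethered by C1–C2 to C3 of an α,β-unsaturated δ-lactone whose alkene is C5=C6. Ring order: temporary lactone ring first, then rings A and B in one operation.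
4. Enabling feature: ring B is a six-membered ring with an sp2 carbon (C8) next to C9, i.e. a latent C8=C9 cyclohexene, and the C3 oxygen lies on ring A cis (1,3) to C6. O3 and C6 can therefore be tied by a one-carbon lactone bridge that activates C5=C6 and relays the C3 configuration to C5 and C10.
5. The precursor comes from (R)-pantolactone (C3, C4 with both methyls, C5) by propargylation, carboxylation, syn-carbocupration (Z-alkene), ester-to-allylsilane conversion and Bestmann lactonisation.

Key step: step 11

Remark on the chemistry: the given SMILES encodes a cis-fused decalin (H on C5 and CH3 on C10 on the same face), with the CH2OAr group on C9 cis to the C10 methyl and the C3 acetate on the opposite face; absolute configuration 3S,5R,9R,10R. The route is built for exactly this stereoisomer.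

Atom numbers are drimane numbers: ring A = C1–C5 and C10; ring B = C5–C10; C11 = the OCH2 carbon on C9; C12 = the exocyclic methylene carbon on C8.

**Route**

Step 1
Reactants: 1 (R)-pantolactone
Product: 2 (2R)-3,3-dimethylbutane-1,2,4-triol
Conditions: LiAlH4, THF, 0 °C to reflux; Fieser work-up
Reagents that add atoms: none
Why: Hydride reduction of the lactone to the triol does not touch the oxygen-bearing stereocentre, which becomes C3 of the target.

Step 2
Reactants: 2 (2R)-3,3-dimethylbutane-1,2,4-triol
Product: 3 [(2R,4R)-2-(4-methoxyphenyl)-5,5-dimethyl-1,3-dioxan-4-yl]methanol (aryl and CH2OH cis, both equatorial)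
Conditions: 4-MeOC6H4CH(OMe)2 (1.1 equiv), camphorsulfonic acid (cat.), CH2Cl2, rt, equilibrating conditions
Reagents that add atoms: 4-methoxybenzaldehyde dimethyl acetal, COc1ccc(C(OC)OC)cc1
Why: Thermodynamic transacetalisation; arylidene acetals prefer the six-membered 1,3-dioxane (here stabilised by the 5,5-dimethyl group), so O3 and O5 are masked together, the primary OH on C2 stays free, and the acetal carbon settles with the aryl group equatorial.

Step 3
Reactants: 3 [(2R,4R)-2-(4-methoxyphenyl)-5,5-dimethyl-1,3-dioxan-4-yl]methanol; 4 1-(trimethylsilyl)propyne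
Product: 6 (2R,4S)-2-(4-methoxyphenyl)-5,5-dimethyl-4-[4-(trimethylsilyl)but-3-yn-1-yl]-1,3-dioxane, via primary triflate 5 (not isolated)
Conditions: Tf2O, 2,6-lutidine, CH2Cl2, −78 °C; crude triflate added to 4/n-BuLi, THF, −78 to −20 °C
Reagents that add atoms: none
Why: SN2 alkylation of the propargylic lithium reagent by the primary triflate (the silyl group blocks the alkyne terminus) forms the C1–C2 bond; no stereocentre is involved.

Step 4
Reactants: 6 silylated alkyne
Product: 7 (2R,4S)-4-(but-3-yn-1-yl)-2-(4-methoxyphenyl)-5,5-dimethyl-1,3-dioxane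
Conditions: K2CO3 (cat.), MeOH, rt
Reagents that add atoms: none
Why: Methanolytic protodesilylation of the alkynylsilane, a standard unmasking of a terminal alkyne.

Step 5
Reactants: 7 terminal alkyne
Product: 9 methyl 5-[(2R,4S)-2-(4-methoxyphenyl)-5,5-dimethyl-1,3-dioxan-4-yl]pent-2-ynoate, via lithium acetylide 8 (not isolated)
Conditions: n-BuLi, THF, −78 °C; ClCO2Me, −78 to 0 °C
Reagents that add atoms: methyl chloroformate, COC(Cl)=O
Why: C-acylation of the lithium acetylide installs C8 as the ester carbon of a 2-alkynoate.

Step 6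
Reactants: 9 alkynoate
Product: 10 methyl (2Z)-3-methyl-5-[(2R,4S)-2-(4-methoxyphenyl)-5,5-dimethyl-1,3-dioxan-4-yl]pent-2-enoate (chain cis to CO2Me)
Conditions: Me2CuLi (from MeLi and CuI), THF, −78 °C; MeOH added at −78 °C, then aqueous NH4Cl
Reagents that add atoms: lithium dimethylcuprate, [Li+].C[Cu-]C
Why: syn-Carbocupration (conjugate addition) of the 2-alkynoate puts methyl and copper cis, so protonation with retention at −78 °C leaves the chain carbon C1 cis to C8 (Z); the cold quench prevents allenoate equilibration.

Step 7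
Reactants: 10 Z-enoate
Product: 12 trimethyl{(3Z)-4-methyl-2-methylidene-6-[(2R,4S)-2-(4-methoxyphenyl)-5,5-dimethyl-1,3-dioxan-4-yl]hex-3-en-1-yl}silane, via bis(silylmethyl) carbinol 11 (not isolated)
Conditions: Me3SiCH2MgCl (4 equiv), anhydrous CeCl3 (4 equiv), THF, −78 °C to rt; then silica gel, CH2Cl2, rt
Reagents that add atoms: (trimethylsilylmethyl)magnesium chloride, C[Si](C)(C)C[Mg]Cl
Why: Double 1,2-addition of the organocerium reagent to the ester followed by Peterson elimination (Bunnelle allylsilane synthesis) turns CO2Me into C8(=C7H2)–C12H2SiMe3 without touching the C9=C10 geometry.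

Step 8
Reactants: 12 dienylsilane acetal
Product: 13 (3S,6Z)-2,2,6-trimethyl-8-methylidene-9-(trimethylsilyl)non-6-ene-1,3-diol
Conditions: pyridinium p-toluenesulfonate (cat.), MeOH, rt
Reagents that add atoms: none
Why: Acid-catalysed transacetalisation to methanol frees O3 and O5; the weak acid should spare the allylsilane.

Step 9
Reactants: 13 diol
Product: 14 (3S,6Z)-3-hydroxy-2,2,6-trimethyl-8-methylidene-9-(trimethylsilyl)non-6-enal
Conditions: TEMPO (10 mol %), PhI(OAc)2 (1.1 equiv), CH2Cl2, rt
Reagents that add atoms: none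
Why: Oxoammonium oxidation is selective for the primary over the hindered secondary alcohol; the aldehyde (C5) has no α-hydrogen, so it can neither epimerise nor eliminate.

Step 10
Reactants: 14 hydroxy aldehyde
Product: 16 (6S)-5,5-dimethyl-6-[(3Z)-3-methyl-5-methylidene-6-(trimethylsilyl)hex-3-en-1-yl]-5,6-dihydro-2H-pyran-2-one, via ester phosphorane 15 (not isolated)
Conditions: Ph3P=C=C=O (1.2 equiv), toluene, 80 °C
Reagents that add atoms: (triphenylphosphoranylidene)ketene, O=C=C=P(c1ccccc1)(c1ccccc1)c1ccccc1
Why: Bestmann lactonisation: the C3 hydroxyl adds to the ketenylidene phosphorane and the resulting ester ylide closes onto the C5 aldehyde by intramolecular Wittig reaction, giving the α,β-unsaturated δ-lactone with a ring-enforced cis C5=C6 alkene.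

Step 11
Reactants: 16 dienyl dihydropyranone
Product: 17 tricyclic lactone: cis-fused Δ8(9)-octalin with CH2SiMe3 on C8, CH3 on C10 cis to H5, and a C6–C(=O)–O–C3 lactone bridge on the face of ring A opposite to H5 and the C10 methyl
Conditions: toluene (0.01 M), BHT (cat.), N,O-bis(trimethylsilyl)acetamide (0.1 equiv, acid scavenger), sealed tube, 170 °C
Reagents that add atoms: none
Why: Thermal intramolecular Diels–Alder reaction (concerted, asynchronous [4+2]) between the 2-(silylmethyl)diene C7=C8–C9=C10 and the lactone alkene C5=C6 forms C5–C10 and C6–C7 in one operation; the closest known reaction type is the intramolecular Diels–Alder reaction of a diene tethered to a cyclic α,β-unsaturated ester (butenolide or dihydropyranone) dienophile. Ring B closes as the cycloaddition ring itself (four diene carbons plus C5 and C6), and ring A closes as the tether ring through the C5–C10 bond, ending 1,3-diaxially bridged by the lactone O–C(=O) unit (a 2-oxabicyclo[3.3.1]nonanone). C5: the two-carbon tether C1–C2 can reach C5 only on the lactone face that carries the C3 side chain, so C10 bonds syn to C2 and the C3 oxygen is forced trans to H5 (C3, from pantolactone, controls C5). C10: the diene is Z at C9=C10 with the tether as the inside substituent, and an inside tether can close only through the transition state that places H5 and the outside methyl on the same face, so the ring fusion is cis; C6 follows from suprafacial addition to the ring alkene and is removed later. Regiochemistry is fixed by the tether, and the only selectivity needed, the pairing of diene face and dienophile face, is left no alternative by the bicyclic constraint. The lactone carbonyl lowers the dienophile LUMO, the gem-dimethyl group and the ring preorganise the chain, and BHT plus the acid scavenger suppress polymerisation and protodesilylation.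

Step 12
Reactants: 17 tricyclic lactone allylsilane
Product: 18 hydroxymethyl lactone: exocyclic C8=C12 alkene, CH2OH on C9 cis to the C10 methyl, lactone bridge intact
Conditions: paraformaldehyde (3 equiv), Me2AlCl (3 equiv), CH2Cl2, −78 to 0 °C
Reagents that add atoms: paraformaldehyde (as formaldehyde), C=O
Why: Hosomi–Sakurai-type SE2′ hydroxymethylation: C9 attacks the formaldehyde–Me2AlCl complex and the β-silyl cation at C8 loses silicon to give the exocyclic alkene; the lactone bridge locks ring A so that C1 is pseudoaxial on the lower face of ring B next to C9 and the lactone carbonyl also lies under ring B, so the electrophile adds axially to C9 from the open face that carries H5 and the C10 methyl, setting C9 with CH2OH cis to that methyl.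

Step 13
Reactants: 18 hydroxymethyl lactone
Product: 19 dihydroxy acid (C6–CO2H, C3–OH, C11–OH)
Conditions: LiOH·H2O, THF/H2O, rt to 40 °C; acidified at 0 °C to pH 4 (1 M HCl); used at once
Reagents that add atoms: lithium hydroxide, [Li+].[OH-]
Why: Saponification of the δ-lactone (acyl–oxygen cleavage) frees O3 with retention and leaves the bridging carbon as a carboxylic acid on C6; immediate use limits relactonisation.

Step 14
Reactants: 19 dihydroxy acid
Product: 20 (3S,5R,9R,10R)-cis-drim-8(12)-ene-3,11-diol (C6 now CH2)
Conditions: 9-mesityl-10-phenylacridinium tetrafluoroborate (5 mol %), PhSSPh (10 mol %), i-Pr2NEt (20 mol %), CF3CH2OH, 450 nm LEDs, rt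
Reagents that add atoms: none
Why: Photoredox hydrodecarboxylation: the excited acridinium oxidises the carboxylate, CO2 is lost, and the secondary C6 radical takes a hydrogen atom from PhSH; free alcohols are tolerated and C6 is no longer a stereocentre.

Step 15
Reactants: 20 diol; 21 isofraxidin (7-hydroxy-6,8-dimethoxycoumarin)
Product: 22 (3S,5R,9R,10R)-11-(6,8-dimethoxy-2-oxo-2H-chromen-7-yloxy)-cis-drim-8(12)-en-3-ol
Conditions: PPh3, DIAD, THF, 0 °C to rt
Reagents that add atoms: none
Why: Mitsunobu etherification at the primary C11 hydroxyl (no stereocentre involved); the neopentylic secondary C3 hydroxyl is too hindered to compete.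

Step 16
Reactants: 22 aryl ether alcohol
Product: 23 target, (3S,5R,9R,10R)-3-acetoxy-11-(6,8-dimethoxy-2-oxo-2H-chromen-7-yloxy)-cis-drim-8(12)-ene
Conditions: Ac2O, pyridine, DMAP (cat.), rt
Reagents that add atoms: acetic anhydride, CC(=O)OC(C)=O
Why: O-Acetylation of the secondary alcohol proceeds with retention at C3 and completes the target.

**Compound list**

1 | (R)-pantolactone | CC1(C)COC(=O)[C@@H]1O | starting material
2 | (2R)-3,3-dimethylbutane-1,2,4-triol | OC[C@H](O)C(C)(C)CO | intermediate
3 | [(2R,4R)-2-(4-methoxyphenyl)-5,5-dimethyl-1,3-dioxan-4-yl]methanol | OC[C@@H]1O[C@H](c2ccc(OC)cc2)OCC1(C)C | intermediate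
4 | 1-(trimethylsilyl)propyne | CC#C[Si](C)(C)C | starting material
5 | primary triflate of 3 | O=S(=O)(OC[C@@H]1O[C@H](c2ccc(OC)cc2)OCC1(C)C)C(F)(F)F | intermediate (not isolated)
6 | (2R,4S)-2-(4-methoxyphenyl)-5,5-dimethyl-4-[4-(trimethylsilyl)but-3-yn-1-yl]-1,3-dioxane | C[Si](C)(C)C#CCC[C@@H]1O[C@H](c2ccc(OC)cc2)OCC1(C)C | intermediate
7 | (2R,4S)-4-(but-3-yn-1-yl)-2-(4-methoxyphenyl)-5,5-dimethyl-1,3-dioxane | C#CCC[C@@H]1O[C@H](c2ccc(OC)cc2)OCC1(C)C | intermediate
8 | lithium acetylide of 7 | [Li]C#CCC[C@@H]1O[C@H](c2ccc(OC)cc2)OCC1(C)C | intermediate (not isolated)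
9 | methyl 5-[(2R,4S)-2-(4-methoxyphenyl)-5,5-dimethyl-1,3-dioxan-4-yl]pent-2-ynoate | COC(=O)C#CCC[C@@H]1O[C@H](c2ccc(OC)cc2)OCC1(C)C | intermediate
10 | methyl (2Z)-3-methyl-5-[(2R,4S)-2-(4-methoxyphenyl)-5,5-dimethyl-1,3-dioxan-4-yl]pent-2-enoate | COC(=O)/C=C(/C)CC[C@@H]1O[C@H](c2ccc(OC)cc2)OCC1(C)C | intermediate
11 | bis(trimethylsilylmethyl) carbinol from 10 | C[Si](C)(C)CC(O)(C[Si](C)(C)C)/C=C(/C)CC[C@@H]1O[C@H](c2ccc(OC)cc2)OCC1(C)C | intermediate (not isolated)
12 | trimethyl{(3Z)-4-methyl-2-methylidene-6-[(2R,4S)-2-(4-methoxyphenyl)-5,5-dimethyl-1,3-dioxan-4-yl]hex-3-en-1-yl}silane | C=C(C[Si](C)(C)C)/C=C(/C)CC[C@@H]1O[C@H](c2ccc(OC)cc2)OCC1(C)C | intermediate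
13 | (3S,6Z)-2,2,6-trimethyl-8-methylidene-9-(trimethylsilyl)non-6-ene-1,3-diol | C=C(C[Si](C)(C)C)/C=C(/C)CC[C@H](O)C(C)(C)CO | intermediate
14 | (3S,6Z)-3-hydroxy-2,2,6-trimethyl-8-methylidene-9-(trimethylsilyl)non-6-enal | C=C(C[Si](C)(C)C)/C=C(/C)CC[C@H](O)C(C)(C)C=O | intermediate
15 | (triphenylphosphoranylidene)acetate ester of 14 | C=C(C[Si](C)(C)C)/C=C(/C)CC[C@H](OC(=O)C=P(c1ccccc1)(c1ccccc1)c1ccccc1)C(C)(C)C=O | intermediate (not isolated)
16 | (6S)-5,5-dimethyl-6-[(3Z)-3-methyl-5-methylidene-6-(trimethylsilyl)hex-3-en-1-yl]-5,6-dihydro-2H-pyran-2-one | O=C1C=CC(C)(C)[C@H](CC/C(C)=C\C(=C)C[Si](C)(C)C)O1 | intermediate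
17 | tricyclic Diels–Alder lactone (cis-fused Δ8(9)-octalin, CH2SiMe3 on C8, C6–C(=O)–O–C3 bridge) | C[Si](C)(C)CC1=C[C@]2(C)CC[C@@H]3OC(=O)[C@H](C1)[C@H]2C3(C)C | intermediate
18 | hydroxymethyl lactone (C8=C12 exocyclic, CH2OH on C9 cis to C10 methyl) | C=C1C[C@@H]3[C@H]2C(C)(C)[C@@H](OC3=O)CC[C@@]2(C)[C@@H]1CO | intermediate
19 | dihydroxy acid (C6–CO2H) | C=C1C[C@@H](C(=O)O)[C@H]2C(C)(C)[C@@H](O)CC[C@@]2(C)[C@@H]1CO | intermediate
20 | (3S,5R,9R,10R)-cis-drim-8(12)-ene-3,11-diol | C=C1CC[C@H]2C(C)(C)[C@@H](O)CC[C@@]2(C)[C@@H]1CO | intermediate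
21 | isofraxidin (7-hydroxy-6,8-dimethoxycoumarin) | COc1cc2ccc(=O)oc2c(OC)c1O | starting material
22 | 11-(6,8-dimethoxy-2-oxo-2H-chromen-7-yloxy)-cis-drim-8(12)-en-3-ol | C=C1CC[C@H]2C(C)(C)[C@@H](O)CC[C@@]2(C)[C@@H]1COc1c(OC)cc2ccc(=O)oc2c1OC | intermediate
23 | target, 3-acetate of 22 | C=C1CC[C@H]2C(C)(C)[C@@H](OC(C)=O)CC[C@@]2(C)[C@@H]1COc1c(OC)cc2ccc(=O)oc2c1OC | target

**Step count and risks**

Total step count: 16. Longest linear sequence: 16 steps, from (R)-pantolactone 1; compounds 4 and 21 enter as commercial materials.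

Steps most likely to fail:

1. Step 11 (key cycloaddition). Risk: bond formation between the hindered lactone β-carbon C5 and the fully substituted diene terminus C10 may be slow, so that [1,5]-hydrogen shift in the Z-diene, polymerisation or loss of silicon competes. Fallback: the dienophile is activated twice. The fallback sets out from 14, which is condensed with dimethyl malonate (piperidinium acetate, toluene, water removal; Knoevenagel condensation followed by lactonising transesterification) to the 3-methoxycarbonyl dihydropyranone F1. This alkylidene-malonate-type dienophile should undergo the same intramolecular Diels–Alder reaction at clearly lower temperature (toluene, 80–110 °C) to the angular ester adduct F2. Krapcho demethoxycarbonylation (LiCl, wet DMSO, 150 °C) then returns to 17; the C6 configuration after reprotonation is of no consequence because C6 later becomes CH2.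

2. Step 12 (hydroxymethylation). Risk: protodesilylation or an ene-type pathway may outrun C–C bond formation, because formaldehyde oligomers act as a proton source and C9 is a hindered nucleophilic site. Fallback: a preformed, aprotic oxocarbenium source replaces formaldehyde. The fallback sets out from 17, which is alkylated with benzyl chloromethyl ether and SnCl4 (CH2Cl2, −78 °C; SE2′ alkylation with an α-chloro ether, same facial control) to the benzyl ether F3. Debenzylation with BCl3 and pentamethylbenzene (CH2Cl2, −78 °C) returns to 18.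

3. Step 14 (hydrodecarboxylation). Risk: the hydroxy acid may relactonise before oxidation, or the excited acridinium may oxidise the alkene instead of the carboxylate. Fallback: a Barton decarboxylation on a fully acylated substrate. The fallback sets out from 19, which is peracetylated (Ac2O, pyridine, DMAP; aqueous work-up) to the diacetoxy acid F4, so that O3 can no longer close back onto the activated carboxyl. The acid chloride ((COCl)2, cat. DMF) is treated with sodium 2-thioxopyridin-1(2H)-olate to give the thiohydroxamate ester F5, and visible-light irradiation with t-BuSH gives the diacetate F6. Selective methanolysis of the primary acetate (K2CO3, MeOH, 0 °C; the neopentylic C3 acetate is far slower) gives the 3-acetoxy alcohol F7, and Mitsunobu reaction of F7 with 21 (PPh3, DIAD) arrives directly at 23.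

Further compounds
F1 | step 11 | methyl (6S)-5,5-dimethyl-6-[(3Z)-3-methyl-5-methylidene-6-(trimethylsilyl)hex-3-en-1-yl]-2-oxo-5,6-dihydro-2H-pyran-3-carboxylate | COC(=O)C1=CC(C)(C)[C@H](CC/C(C)=C\C(=C)C[Si](C)(C)C)OC1=O
F2 | step 11 | tricyclic lactone adduct with CO2Me on C6 | C[Si](C)(C)CC1=C[C@]2(C)CC[C@@H]3OC(=O)[C@](C(=O)OC)(C1)[C@H]2C3(C)C
F3 | step 12 | benzyl ether of 18 | C=C1C[C@@H]3[C@H]2C(C)(C)[C@@H](OC3=O)CC[C@@]2(C)[C@@H]1COCc1ccccc1
F4 | step 14 | 3,11-diacetoxy acid from 19 | C=C1C[C@@H](C(=O)O)[C@H]2C(C)(C)[C@@H](OC(C)=O)CC[C@@]2(C)[C@@H]1COC(C)=O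
F5 | step 14 | 2-thioxopyridin-1(2H)-yl ester of F4 | C=C1C[C@@H](C(=O)ON3C=CC=CC3=S)[C@H]2C(C)(C)[C@@H](OC(C)=O)CC[C@@]2(C)[C@@H]1COC(C)=O
F6 | step 14 | 3,11-diacetate of 20 | C=C1CC[C@H]2C(C)(C)[C@@H](OC(C)=O)CC[C@@]2(C)[C@@H]1COC(C)=O
F7 | step 14 | 3-acetate of 20 (free C11 hydroxyl) | C=C1CC[C@H]2C(C)(C)[C@@H](OC(C)=O)CC[C@@]2(C)[C@@H]1CO
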